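## Structural features

The target is a 2,3-dihydrobenzofuran: benzene ring A is fused to the oxygen heterocycle ring B (O1, C2, C3, C3a, C7a). C2 carries the guaiacyl ring C (4-hydroxy-3-methoxyphenyl) and C3 a hydroxymethyl group. Ring A carries a methoxy group at C7 and, at C5, a three-carbon chain that ends in a primary hydrogen sulfate. The only stereocentres, C2 (S) and C3 (R), are adjacent and trans on ring B. The fragile groups are the sulfate monoester (acid-labile, so it must arrive late), the free phenol (oxidation) and the C2–O1 bond. That bond is a benzylic aryl ether: it can ionise in acid when ring C is electron-rich, can be hydrogenolysed, and can be expelled by β-elimination while C3 carries a carbonyl group. The real difficulties are setting the trans C2/C3 pair in the absolute sense and telling two primary alcohols apart so that only the chain oxygen is sulfated. The key step exploits the fact that ring B plus the hydroxymethyl carbon is the pyranone ring of a flavanone with its carbonyl carbon pushed out: a 1,2-shift of the ring A carbon (C4a of the flavanone) from C4 to C3 forms C3–C3a, turns C4 into the exocyclic carboxyl carbon and creates C3 under the control of C2.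

## Logic of the disconnections

**17 to 16.** The cuts are the two C–H bonds of the hydroxymethyl group (alcohol back to methyl ester) and the O–H of the ring C phenol (back to a pivalate). The reason is that the ester left by the ring contraction is itself the protecting group of the future C3 alcohol, so the chain oxygen can be sulfated before the ester is reduced. The gain is that no alcohol has to be protected and unmasked again, and the route does not end with a hydrogenolysis next to the benzylic C2–O1 bond. The demand is a hydride source that reduces an ester and cleaves an aryl ester but leaves a sulfate monoester anion alone; a borohydride meets it.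

**16 to 15.** The S–O bond of the sulfate is cut. In 15 the chain hydroxyl is the only free OH, so sulfation needs no selectivity. The demand is a mild, weakly basic sulfating agent, because the C3 ester is β to O1.

**15 to 14.** The O–CH2Ph bond of the chain ether is cut. A benzyl ether is chosen over a silyl ether because it is indifferent to the strong acid of the ring contraction and leaves under neutral conditions. The demand is that hydrogenolysis spares the more hindered, electron-poor C2–O1 bond.

**14 to 11 (key).** The C3–C3a bond is cut and the C4–C4a bond of a chromanone is restored. The gain is large: the trans dihydrobenzofuran ester with two stereocentres becomes a flavanone with one, which catalytic asymmetric methods can reach. The demand is that the ring A carbon, and not the C2 aryl group, migrates, and that C2 survives acid and oxidant. For that reason the ring C oxygen in 11 is a pivalate and not a benzyl ether. An alkoxy group para to C2 would raise the migratory aptitude of ring C (the isoflavone pathway), would help the C2–O1 bond to ionise (racemisation) and would make ring C a target for the iodine oxidant.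

**11 to 7 and 10.** The C2–aryl bond is cut. This is the only stereocentre set by a catalyst, and it joins two fragments of similar size. The demand is a base-free, face-selective aryl transfer, since base would open the pyranone ring and cleave the pivalate. A pyridine-oxazoline complex of divalent palladium meets it, and such catalysts work best with electron-poor arylboronic acids like 10.

**10 to 9 to 8.** The B–O bonds of the pinacol ester and the O–acyl bond are cut, leading to commercial 8. The demand is a boronate cleavage mild enough for the aryl ester.

**7 to 4 and 5 (through 6).** The C6–CH2 bond is cut. The chain arrives with its oxygen already protected and the arene keeps the correct 6,8-pattern. The demand is an sp2–sp3 coupling gentle enough for the base-sensitive pyranone.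

**4 to 2 (through 3), and 2 to 1.** The O1–C2 and C2–C3 bonds of the pyranone are cut back to a methyl ketone and a one-carbon amide acetal, then the C–Br bond is cut. In 1 the hydroxyl (para-directing) and acetyl (meta-directing) groups both point to the carbon that must carry the bromine, so regiochemistry is not in doubt.

## Other disconnections considered

**Alternative 1:** Gold-catalysed furan-yne phenol synthesis. The cut removes C3a–C7a and C6–C7, so ring A is assembled from a 2,4-disubstituted furan and an ethynyl ether, and ring B closes in the same event. In the forward sense the acyclic ether A2 would be treated with Ph3PAuNTf2 (monovalent gold) to give phenol A1.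
- In its favour: two rings and two C–C bonds form in one redox-neutral step at ambient temperature, without acid or oxidant. On bond-forming economy of the key step and on mildness toward the C2–O1 bond it is better than the chosen plan. C3 already carries a benzyloxymethyl group, so the two primary alcohols are told apart from the start, which is at least equal to the chosen plan.
- Against it: both stereocentres must be built beforehand in an open chain, so the key step relays nothing. The ethynyl ether of a secondary benzylic alcohol is prone to hydration and to sigmatropic shift to a ketene, and needs strongly basic chemistry for its preparation. An oxygen directly on the alkyne changes the polarisation of the gold-bound alkyne relative to the carbon- and nitrogen-tethered cases. A1 carries a free C7 phenol, which costs a methylation.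
- Comparison: structurally it builds more of the skeleton per step. Mechanistically it offers no stereochemical correction, whereas the chosen plan sets C3 under C2 control with thermodynamic backing. In step count it should be clearly longer, because A2 needs a multi-step stereoselective synthesis.

**Alternative 2:** Aryl radical 5-exo cyclisation with oxygen trapping. The cut removes C3–C3a and the C–O bond of the hydroxymethyl group. Aryl iodide A4 would be treated with Bu3SnH under air to give alcohol A3.
- In its favour: A4 is only a few steps from simple materials, and the hydroxymethyl group appears at its final oxidation level, so no ester reduction is needed. On redox economy and on length of the way to the cyclisation substrate it is better than the chosen plan. It forms the same C3–C3a bond as the chosen plan.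
- Against it: the C3 configuration is set kinetically in the radical addition and cannot be corrected afterwards, since A3 has no epimerisable centre. The aryl radical can abstract the doubly activated C2 hydrogen, which would scramble C2. Oxygen capture competes with direct reduction by the tin hydride. The aryl ether bond of A4 would have to be made with clean inversion at a carbon that is both benzylic and allylic. A3 has its C3 hydroxyl free and the chain oxygen silylated, so an extra protection is needed before sulfation, and stoichiometric tin has to be removed.
- Comparison: equal in the bond formed and shorter before the key step. It is weaker in stereocontrol (kinetic versus thermodynamic trans) and in the endgame, where the chosen plan uses the ester as a built-in protecting group.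

**Alternative 3:** Diels–Alder benzannulation on a trans butyrolactone. The cut removes C5–C6 and C7–C7a. Alkylidene lactone A6 would be converted to silyl dienol ether A7, which adds the ynone A8; loss of silanol would aromatise ring A and give ketone A5.
- In its favour: the trans C2/C3 pair is set on a lactone, where it is thermodynamically favoured and independent of ring A. The regiochemistry follows from the polarisation of diene and dienophile. C3 carries a benzyl ether from the start, which equals or betters the chosen plan in differentiating the alcohols.
- Against it: A5 carries an acetyl group where a methoxy group is needed, so a Baeyer–Villiger oxidation, a hydrolysis and a methylation follow. A7 is a sensitive ketene acetal that may react by conjugate addition without closing the ring. In the aromatisation the ring oxygen O1 can leave in place of the silyloxy group, which would open ring B.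
- Comparison: structurally more convergent on ring A. Mechanistically it carries a branch point at the aromatisation that the chosen plan does not have. In step count it is the longest, because of the lactone synthesis and the three-step correction at C7.

Key step: step 7

Assumptions: (a) the (R)-configured pyridine-oxazoline ligand is specified on the expectation that the facial preference known for cyclic enones carries over to chromone 7; the antipodal ligand would be used if the sense proved to be the reverse. (b) 16 is handled as its sodium salt, and 17 is released as the free hydrogen sulfate, as drawn, only at the end.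

## Route

Step 1
Reactants: 1 1-(2-hydroxy-3-methoxyphenyl)ethan-1-one
Product: 2 1-(5-bromo-2-hydroxy-3-methoxyphenyl)ethan-1-one
Conditions: NBS (1.05 eq), MeCN, 0 °C → rt
Reagents that add atoms: N-bromosuccinimide, O=C1CCC(=O)N1Br
Why: Electrophilic aromatic bromination; the hydroxyl group directs para and the acetyl group meta, both to C5, and the two ortho positions of the phenol are occupied.

Step 2
Reactants: 2 1-(5-bromo-2-hydroxy-3-methoxyphenyl)ethan-1-one
Product: 4 6-bromo-8-methoxy-4H-chromen-4-one, via enaminone 3 (not isolated)
Conditions: Me2NCH(OMe)2, toluene, 100 °C; then conc. HCl, CH2Cl2, 40 °C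
Reagents that add atoms: N,N-dimethylformamide dimethyl acetal, CN(C)C(OC)OC
Why: Condensation of the methyl ketone with the amide acetal gives the enaminone; acid then promotes addition of the phenol oxygen to the β-carbon and loss of dimethylamine (enaminone route to chromones).

Step 3
Reactants: 5 allyl benzyl ether, [(prop-2-en-1-yloxy)methyl]benzene; 4 6-bromo-8-methoxy-4H-chromen-4-one
Product: 7 6-[3-(benzyloxy)propyl]-8-methoxy-4H-chromen-4-one, via alkylborane 6 (not isolated)
Conditions: 9-BBN, THF, 0 °C → rt; then 4, Pd(dppf)Cl2 (5 mol %), AsPh3, Cs2CO3, DMF/H2O, rt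
Reagents that add atoms: none
Why: Anti-Markovnikov hydroboration followed by B-alkyl Suzuki–Miyaura coupling; the divalent palladium precatalyst is reduced in the flask to zerovalent palladium, which inserts into the C6–Br bond, and carbonate at room temperature should spare the base-sensitive pyranone.

Step 4
Reactants: 8 2-methoxy-4-(4,4,5,5-tetramethyl-1,3,2-dioxaborolan-2-yl)phenol
Product: 9 2-methoxy-4-(4,4,5,5-tetramethyl-1,3,2-dioxaborolan-2-yl)phenyl 2,2-dimethylpropanoate
Conditions: t-BuCOCl, NEt3, DMAP (cat.), CH2Cl2, 0 °C → rt
Reagents that add atoms: pivaloyl chloride, CC(C)(C)C(=O)Cl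
Why: DMAP-catalysed O-acylation of the phenol; the pivalate withdraws electron density from ring C, resists acid and falls to hydride at the end.

Step 5
Reactants: 9 2-methoxy-4-(4,4,5,5-tetramethyl-1,3,2-dioxaborolan-2-yl)phenyl 2,2-dimethylpropanoate
Product: 10 [3-methoxy-4-(2,2-dimethylpropanoyloxy)phenyl]boronic acid
Conditions: NaIO4, NH4OAc, acetone/H2O, rt
Reagents that add atoms: water, O
Why: Periodate cleaves the pinacol released in the hydrolysis equilibrium and so drives the boronate ester to the free boronic acid in a near-neutral buffer that leaves the hindered aryl ester alone.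

Step 6
Reactants: 7 6-[3-(benzyloxy)propyl]-8-methoxy-4H-chromen-4-one; 10 [3-methoxy-4-(2,2-dimethylpropanoyloxy)phenyl]boronic acid
Product: 11 4-[(2S)-6-[3-(benzyloxy)propyl]-8-methoxy-4-oxo-3,4-dihydro-2H-chromen-2-yl]-2-methoxyphenyl 2,2-dimethylpropanoate
Conditions: Pd(OCOCF3)2 (5 mol %), (R)-4-tert-butyl-2-(pyridin-2-yl)-4,5-dihydro-1,3-oxazole (6 mol %), NH4PF6 (30 mol %), H2O (5 eq), ClCH2CH2Cl, 60 °C
Reagents that add atoms: none
Why: Enantioselective conjugate addition of an arylboronic acid to a chromone catalysed by a cationic divalent palladium pyridine-oxazoline complex: transmetalation, insertion of the enone on the face left open by the tert-butyl group (sets C2 as S) and protonolysis of the palladium enolate by water. The medium is base-free, so neither the pyranone nor the pivalate is at risk, and the electron-poor boronic acid is the kind of partner this catalyst handles best.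

Step 7
Reactants: 11 4-[(2S)-6-[3-(benzyloxy)propyl]-8-methoxy-4-oxo-3,4-dihydro-2H-chromen-2-yl]-2-methoxyphenyl 2,2-dimethylpropanoate
Product: 14 methyl (2S,3S)-5-[3-(benzyloxy)propyl]-7-methoxy-2-[3-methoxy-4-(2,2-dimethylpropanoyloxy)phenyl]-2,3-dihydro-1-benzofuran-3-carboxylate, via methyl enol ether 12 (not isolated), via trimethyl orthoester 13 (not isolated)
Conditions: PhI(OAc)2 (1.2 eq), conc. H2SO4 (0.5 eq), HC(OMe)3, 0 °C → rt; then H2O, then aq. NaHCO3
Reagents that add atoms: trimethyl orthoformate, COC(OC)OC; water, O
Why: Acid and HC(OMe)3 convert the ketone through its dimethyl ketal into enol ether 12, whose C3 attacks the trivalent iodine centre of PhI(OAc)2 on the face away from the C2 aryl group while methanol re-forms the ketal at C4. With the iodanyl group equatorial and trans to the aryl group, the C4–C4a bond lies antiperiplanar to the C3–iodine bond, and the ring A carbon C4a shifts from C4 to C3 through a bridged phenonium-type ion as iodobenzene and acetate leave, with inversion at C3. The dimethoxycarbenium ion so formed is caught by methanol as orthoester 13, which the aqueous acidic work-up hydrolyses to ester 14. The closest known reaction type is the oxidative ring contraction of flavanones by trivalent iodine or thallium trinitrate, itself a cyclic case of the 1,2-aryl shift of α-functionalised aryl ketone ketals to 2-arylalkanoates. Ring B is closed by contraction, not by cyclisation: the six-membered pyranone loses C4 to the exocyclic position as C3–C3a forms and C4–C4a breaks. C2 is carried over unchanged from 11; the new centre C3 is set by anti attack of iodine followed by invertive migration, which places the ester carbon trans to the aryl group, and the acidic medium can epimerise any cis ester to the more stable trans isomer. The step needs migration of the ring A carbon in preference to migration of the C2 aryl group, loss of the C2 hydrogen (flavone) or capture of methanol at C3. The ring oxygen O1 ortho to C4a stabilises the bridged ion (the C8 methoxy group is meta to C4a and adds little), while the acyloxy group para to C2 makes ring C a poor migrating group, a poor donor for C2–O1 ionisation and a poor substrate for the oxidant. The primary benzyl ether is inert to both acid and oxidant.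

Step 8
Reactants: 14 methyl (2S,3S)-5-[3-(benzyloxy)propyl]-7-methoxy-2-[3-methoxy-4-(2,2-dimethylpropanoyloxy)phenyl]-2,3-dihydro-1-benzofuran-3-carboxylate
Product: 15 methyl (2S,3S)-5-(3-hydroxypropyl)-7-methoxy-2-[3-methoxy-4-(2,2-dimethylpropanoyloxy)phenyl]-2,3-dihydro-1-benzofuran-3-carboxylate
Conditions: H2 (1 atm), 10 % Pd/C, EtOAc, rt
Reagents that add atoms: none
Why: Hydrogenolysis of an unhindered primary benzyl ether under neutral conditions, which avoids base-induced β-elimination of O1 from the ester enolate; the secondary, hindered C2–O1 bond on an electron-poor aryl ring should react much more slowly.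

Step 9
Reactants: 15 methyl (2S,3S)-5-(3-hydroxypropyl)-7-methoxy-2-[3-methoxy-4-(2,2-dimethylpropanoyloxy)phenyl]-2,3-dihydro-1-benzofuran-3-carboxylate
Product: 16 sodium 3-[(2S,3S)-7-methoxy-3-(methoxycarbonyl)-2-[3-methoxy-4-(2,2-dimethylpropanoyloxy)phenyl]-2,3-dihydro-1-benzofuran-5-yl]propyl sulfate
Conditions: SO3·pyridine (3 eq), pyridine, rt; then aq. NaHCO3
Reagents that add atoms: sulfur trioxide–pyridine complex, [O-]S(=O)(=O)[n+]1ccccc1; sodium hydrogen carbonate, [Na+].OC([O-])=O
Why: O-sulfation of the only free hydroxyl with the sulfur trioxide amine complex; the other primary oxygen is still an ester carbon and the phenol still a pivalate, so no selectivity is required.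

Step 10
Reactants: 16 sodium 3-[(2S,3S)-7-methoxy-3-(methoxycarbonyl)-2-[3-methoxy-4-(2,2-dimethylpropanoyloxy)phenyl]-2,3-dihydro-1-benzofuran-5-yl]propyl sulfate
Product: 17 3-[(2S,3R)-2-(4-hydroxy-3-methoxyphenyl)-3-(hydroxymethyl)-7-methoxy-2,3-dihydro-1-benzofuran-5-yl]propyl hydrogen sulfate
Conditions: LiBH4 (excess), THF/MeOH, 0 °C → rt; then 1 M HCl to pH 2, 0 °C, desalting on C18 silica (H2O, then MeOH)
Reagents that add atoms: none
Why: Borohydride reduction of the methyl ester to the primary alcohol with concurrent reductive cleavage of the activated aryl pivalate; sulfate monoester anions are inert to borohydride. Neither stereocentre is touched, and the C3 descriptor changes from S to R only because the substituent priorities change.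

## Compound list

1 | 1-(2-hydroxy-3-methoxyphenyl)ethan-1-one | CC(=O)c1cccc(OC)c1O | starting material
2 | 1-(5-bromo-2-hydroxy-3-methoxyphenyl)ethan-1-one | CC(=O)c1cc(Br)cc(OC)c1O | intermediate
3 | (2E)-1-(5-bromo-2-hydroxy-3-methoxyphenyl)-3-(dimethylamino)prop-2-en-1-one | CN(C)/C=C/C(=O)c1cc(Br)cc(OC)c1O | intermediate
4 | 6-bromo-8-methoxy-4H-chromen-4-one | O=c1ccoc2c(OC)cc(Br)cc12 | intermediate
5 | allyl benzyl ether, [(prop-2-en-1-yloxy)methyl]benzene | C=CCOCc1ccccc1 | starting material
6 | 9-[3-(benzyloxy)propyl]-9-borabicyclo[3.3.1]nonane | C(CCOCc1ccccc1)B1C2CCCC1CCC2 | intermediate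
7 | 6-[3-(benzyloxy)propyl]-8-methoxy-4H-chromen-4-one | O=c1ccoc2c(OC)cc(CCCOCc3ccccc3)cc12 | intermediate
8 | 2-methoxy-4-(4,4,5,5-tetramethyl-1,3,2-dioxaborolan-2-yl)phenol | COc1cc(B2OC(C)(C)C(C)(C)O2)ccc1O | starting material
9 | 2-methoxy-4-(4,4,5,5-tetramethyl-1,3,2-dioxaborolan-2-yl)phenyl 2,2-dimethylpropanoate | COc1cc(B2OC(C)(C)C(C)(C)O2)ccc1OC(=O)C(C)(C)C | intermediate
10 | [3-methoxy-4-(2,2-dimethylpropanoyloxy)phenyl]boronic acid | COc1cc(B(O)O)ccc1OC(=O)C(C)(C)C | intermediate
11 | 4-[(2S)-6-[3-(benzyloxy)propyl]-8-methoxy-4-oxo-3,4-dihydro-2H-chromen-2-yl]-2-methoxyphenyl 2,2-dimethylpropanoate | COc1cc([C@@H]2CC(=O)c3cc(CCCOCc4ccccc4)cc(OC)c3O2)ccc1OC(=O)C(C)(C)C | intermediate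
12 | 4-[(2S)-6-[3-(benzyloxy)propyl]-4,8-dimethoxy-2H-chromen-2-yl]-2-methoxyphenyl 2,2-dimethylpropanoate | COc1cc([C@@H]2C=C(OC)c3cc(CCCOCc4ccccc4)cc(OC)c3O2)ccc1OC(=O)C(C)(C)C | intermediate
13 | 4-[(2S,3S)-5-[3-(benzyloxy)propyl]-7-methoxy-3-(trimethoxymethyl)-2,3-dihydro-1-benzofuran-2-yl]-2-methoxyphenyl 2,2-dimethylpropanoate | COc1cc([C@H]2Oc3c(OC)cc(CCCOCc4ccccc4)cc3[C@@H]2C(OC)(OC)OC)ccc1OC(=O)C(C)(C)C | intermediate
14 | methyl (2S,3S)-5-[3-(benzyloxy)propyl]-7-methoxy-2-[3-methoxy-4-(2,2-dimethylpropanoyloxy)phenyl]-2,3-dihydro-1-benzofuran-3-carboxylate | COc1cc([C@H]2Oc3c(OC)cc(CCCOCc4ccccc4)cc3[C@@H]2C(=O)OC)ccc1OC(=O)C(C)(C)C | intermediate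
15 | methyl (2S,3S)-5-(3-hydroxypropyl)-7-methoxy-2-[3-methoxy-4-(2,2-dimethylpropanoyloxy)phenyl]-2,3-dihydro-1-benzofuran-3-carboxylate | COc1cc([C@H]2Oc3c(OC)cc(CCCO)cc3[C@@H]2C(=O)OC)ccc1OC(=O)C(C)(C)C | intermediate
16 | sodium 3-[(2S,3S)-7-methoxy-3-(methoxycarbonyl)-2-[3-methoxy-4-(2,2-dimethylpropanoyloxy)phenyl]-2,3-dihydro-1-benzofuran-5-yl]propyl sulfate | COc1cc([C@H]2Oc3c(OC)cc(CCCOS(=O)(=O)[O-])cc3[C@@H]2C(=O)OC)ccc1OC(=O)C(C)(C)C.[Na+] | intermediate
17 | 3-[(2S,3R)-2-(4-hydroxy-3-methoxyphenyl)-3-(hydroxymethyl)-7-methoxy-2,3-dihydro-1-benzofuran-5-yl]propyl hydrogen sulfate | COc1cc([C@H]2Oc3c(OC)cc(CCCOS(=O)(=O)O)cc3[C@@H]2CO)ccc1O | target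

## Step count and risks

Total step count: 10. Longest linear sequence: 8 steps (1, 2, 3, 6, 7, 8, 9, 10); steps 4 and 5 form a two-step side branch.

**Step 7 (key step).**
- What may go wrong: diversion of the C3-iodanyl ketal into loss of the C2 hydrogen (flavone formation) or into capture of methanol at C3; residual migration of the C2 aryl group; acid-induced opening of the C2–O1 bond with loss of enantiomeric purity; over-oxidation of the electron-rich ring A.
- Fallback: this sets out from 11 and returns at 14, and makes the same C3–C3a bond by a carbene-type 1,2-shift without oxidant or strong acid. Acylation of the lithium enolate of 11 (LiN(SiMe3)2, CF3CO2CH2CF3, THF, −78 °C) would give the 3-trifluoroacetyl ketone F1. Detrifluoroacetylative diazo transfer (MsN3, NEt3, H2O, MeCN) would convert it into the 3-diazo ketone F2. Irradiation at 365 nm in methanol should then bring about a Wolff rearrangement in which the same ring A carbon migrates to C3 and methanol adds, to give 14 together with its cis C3 epimer F3. A catalytic amount of DBU in toluene would equilibrate F3 to 14. The low temperature of the enolisation is meant to outrun ring opening of the enolate.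

**Step 6.**
- What may go wrong: slow insertion into the electron-rich chromone, competing protodeboronation, or insufficient facial selectivity.
- Fallback: this sets out from 7 (with 10) and returns at 11, replacing asymmetric addition by resolution. The same addition with the achiral ligand 2,2'-bipyridine in place of the oxazoline would give the racemic flavanone F4. Kinetic resolution by asymmetric transfer hydrogenation (RuCl[TsDPEN](p-cymene), a divalent ruthenium catalyst, HCO2H/NEt3) would follow, with the diamine enantiomer chosen so that the (R)-ketone is the fast-reacting one. The (R)-ketone would be reduced to the cis alcohol F5 and 11 would be left behind, at the cost of half the material.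

**Step 3.**
- What may go wrong: opening of the pyranone ring by aqueous base during the coupling, or reduction of the C–Br bond in competition with slow transmetalation.
- Fallback: this sets out from 2 (with 6) and returns at 7, with the order of coupling and ring formation reversed. Borane 6 would be coupled with the base-stable phenol 2 (Pd(OAc)2, SPhos, K3PO4, THF/H2O, 60 °C) to give the ketone F6. Me2NCH(OMe)2 and then HCl would convert F6 through the enaminone F7 into 7.

**Step 8.**
- What may go wrong: competing hydrogenolytic opening of ring B at the benzylic C2–O1 bond, or a sluggish debenzylation that invites it.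
- Fallback: this sets out from 14 and returns at 15, and uses a cationic in place of a reductive cleavage. BCl3 with pentamethylbenzene as cation scavenger in CH2Cl2 at −78 °C would remove the primary benzyl ether. The electron-poor ring C disfavours ionisation at C2, and the aryl methyl ethers are expected to survive at this temperature. No new compound is involved.

**Step 10.**
- What may go wrong: incomplete cleavage of the hindered pivalate, β-elimination of O1 from the ester enolate before reduction, poor solubility of the salt, or loss of the sulfate during the acidic release.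
- Fallback: this sets out from 14 and returns at 17, reverting to the conventional order in which the sulfate is never exposed to hydride. LiAlH4 (THF, 0 °C) would reduce the ester and cleave the pivalate to give the phenol-alcohol F8. Ac2O/pyridine would give the diacetate F9. Hydrogenolysis (H2, Pd/C) would free the chain alcohol F10. SO3·pyridine followed by NaHCO3 would give the sulfate salt F11. K2CO3 in methanol and then acidification as in step 10 would remove both acetates and give 17. This costs two more steps.

## Further compounds

F1 | step 7 | 4-[(2S)-6-[3-(benzyloxy)propyl]-8-methoxy-4-oxo-3-(trifluoroacetyl)-3,4-dihydro-2H-chromen-2-yl]-2-methoxyphenyl 2,2-dimethylpropanoate (C3 enolisable, not assigned) | COc1cc([C@@H]2C(C(=O)C(F)(F)F)C(=O)c3cc(CCCOCc4ccccc4)cc(OC)c3O2)ccc1OC(=O)C(C)(C)C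
F2 | step 7 | 4-[(2R)-6-[3-(benzyloxy)propyl]-3-diazo-8-methoxy-4-oxo-3,4-dihydro-2H-chromen-2-yl]-2-methoxyphenyl 2,2-dimethylpropanoate (same spatial arrangement at C2 as in 11; the descriptor changes because the diazo carbon outranks the aryl group) | COc1cc([C@@H]2C(=[N+]=[N-])C(=O)c3cc(CCCOCc4ccccc4)cc(OC)c3O2)ccc1OC(=O)C(C)(C)C
F3 | step 7 | methyl (2S,3R)-5-[3-(benzyloxy)propyl]-7-methoxy-2-[3-methoxy-4-(2,2-dimethylpropanoyloxy)phenyl]-2,3-dihydro-1-benzofuran-3-carboxylate (cis epimer of 14) | COc1cc([C@H]2Oc3c(OC)cc(CCCOCc4ccccc4)cc3[C@H]2C(=O)OC)ccc1OC(=O)C(C)(C)C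
F4 | step 6 | racemic 4-[6-[3-(benzyloxy)propyl]-8-methoxy-4-oxo-3,4-dihydro-2H-chromen-2-yl]-2-methoxyphenyl 2,2-dimethylpropanoate | COc1cc(C2CC(=O)c3cc(CCCOCc4ccccc4)cc(OC)c3O2)ccc1OC(=O)C(C)(C)C
F5 | step 6 | 4-[(2R,4R)-6-[3-(benzyloxy)propyl]-4-hydroxy-8-methoxy-3,4-dihydro-2H-chromen-2-yl]-2-methoxyphenyl 2,2-dimethylpropanoate (cis) | COc1cc([C@H]2C[C@@H](O)c3cc(CCCOCc4ccccc4)cc(OC)c3O2)ccc1OC(=O)C(C)(C)C
F6 | step 3 | 1-{5-[3-(benzyloxy)propyl]-2-hydroxy-3-methoxyphenyl}ethan-1-one | CC(=O)c1cc(CCCOCc2ccccc2)cc(OC)c1O
F7 | step 3 | (2E)-1-{5-[3-(benzyloxy)propyl]-2-hydroxy-3-methoxyphenyl}-3-(dimethylamino)prop-2-en-1-one | CN(C)/C=C/C(=O)c1cc(CCCOCc2ccccc2)cc(OC)c1O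
F0 | step 8 | none | none
F8 | step 10 | 4-[(2S,3R)-5-[3-(benzyloxy)propyl]-3-(hydroxymethyl)-7-methoxy-2,3-dihydro-1-benzofuran-2-yl]-2-methoxyphenol | COc1cc([C@H]2Oc3c(OC)cc(CCCOCc4ccccc4)cc3[C@@H]2CO)ccc1O
F9 | step 10 | [(2S,3R)-2-(4-acetoxy-3-methoxyphenyl)-5-[3-(benzyloxy)propyl]-7-methoxy-2,3-dihydro-1-benzofuran-3-yl]methyl acetate | COc1cc([C@H]2Oc3c(OC)cc(CCCOCc4ccccc4)cc3[C@@H]2COC(C)=O)ccc1OC(C)=O
F10 | step 10 | [(2S,3R)-2-(4-acetoxy-3-methoxyphenyl)-5-(3-hydroxypropyl)-7-methoxy-2,3-dihydro-1-benzofuran-3-yl]methyl acetate | COc1cc([C@H]2Oc3c(OC)cc(CCCO)cc3[C@@H]2COC(C)=O)ccc1OC(C)=O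
F11 | step 10 | sodium 3-[(2S,3R)-3-(acetoxymethyl)-2-(4-acetoxy-3-methoxyphenyl)-7-methoxy-2,3-dihydro-1-benzofuran-5-yl]propyl sulfate | COc1cc([C@H]2Oc3c(OC)cc(CCCOS(=O)(=O)[O-])cc3[C@@H]2COC(C)=O)ccc1OC(C)=O.[Na+]
A1 | alternative 1 | (2S,3R)-3-(benzyloxymethyl)-2-(4-benzyloxy-3-methoxyphenyl)-5-[3-(tert-butyldimethylsilyloxy)propyl]-2,3-dihydro-1-benzofuran-7-ol | COc1cc([C@H]2Oc3c(O)cc(CCCO[Si](C)(C)C(C)(C)C)cc3[C@@H]2COCc2ccccc2)ccc1OCc1ccccc1
A2 | alternative 1 | (1S,2R)-3-(benzyloxy)-1-(4-benzyloxy-3-methoxyphenyl)-1-(ethynyloxy)-2-{4-[3-(tert-butyldimethylsilyloxy)propyl]furan-2-yl}propane | COc1cc([C@@H](OC#C)[C@@H](COCc2ccccc2)c2cc(CCCO[Si](C)(C)C(C)(C)C)co2)ccc1OCc1ccccc1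
A3 | alternative 2 | [(2S,3R)-2-(4-benzyloxy-3-methoxyphenyl)-5-[3-(tert-butyldimethylsilyloxy)propyl]-7-methoxy-2,3-dihydro-1-benzofuran-3-yl]methanol | COc1cc([C@H]2Oc3c(OC)cc(CCCO[Si](C)(C)C(C)(C)C)cc3[C@@H]2CO)ccc1OCc1ccccc1
A4 | alternative 2 | 2-{[(1S)-1-(4-benzyloxy-3-methoxyphenyl)prop-2-en-1-yl]oxy}-1-iodo-3-methoxy-5-[3-(tert-butyldimethylsilyloxy)propyl]benzene | COc1cc([C@H](C=C)Oc2c(I)cc(CCCO[Si](C)(C)C(C)(C)C)cc2OC)ccc1OCc1ccccc1
A5 | alternative 3 | 1-[(2S,3R)-3-(benzyloxymethyl)-2-(4-benzyloxy-3-methoxyphenyl)-5-[3-(tert-butyldimethylsilyloxy)propyl]-2,3-dihydro-1-benzofuran-7-yl]ethan-1-one | COc1cc([C@H]2Oc3c(C(C)=O)cc(CCCO[Si](C)(C)C(C)(C)C)cc3[C@@H]2COCc2ccccc2)ccc1OCc1ccccc1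
A6 | alternative 3 | (3E,4R,5S)-4-(benzyloxymethyl)-5-(4-benzyloxy-3-methoxyphenyl)-3-[5-(tert-butyldimethylsilyloxy)pentylidene]oxolan-2-one | COc1cc([C@H]2OC(=O)/C(=C/CCCCO[Si](C)(C)C(C)(C)C)[C@@H]2COCc2ccccc2)ccc1OCc1ccccc1
A7 | alternative 3 | (4R,5S)-4-(benzyloxymethyl)-5-(4-benzyloxy-3-methoxyphenyl)-2-(tert-butyldimethylsilyloxy)-3-[(1E)-5-(tert-butyldimethylsilyloxy)pent-1-en-1-yl]-4,5-dihydrofuran | COc1cc([C@H]2OC(O[Si](C)(C)C(C)(C)C)=C(/C=C/CCCO[Si](C)(C)C(C)(C)C)[C@@H]2COCc2ccccc2)ccc1OCc1ccccc1
A8 | alternative 3 | but-3-yn-2-one | CC(=O)C#C
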